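The rate constants of the winter flask are not given, so the reckoning starts from its charges and readings.

| flask | left-handed substrate | right-handed substrate | reagent | racemization catalyst | temperature | remark | time |
|---|---|---|---|---|---|---|---|
| winter | 5 mM | 5 mM | 12.5 mM | 70 µM | 110 °C | the very flask that is asked about, followed so far |  |
| midnight | 10 mM | 10 mM | 12.5 mM | 70 µM | 105 °C | run made earlier |  |
| flask | 5.0 mM | 5.0 mM | 12.5 mM | 70 µM | 110 °C |  | 25 min |

- winter (time / min: left-handed product / %): 2.00: 58.0; 4.00: 55.2; 8.00: 59.1; 12.0: 56.3; 25.0: 57.5
- midnight (time / s: left-handed product / %): 10.0: 31.6; 15.0: 34.4; 30.0: 36.9; 60.0: 37.6; 120: 38.1

(scatter of a reading: 1 percentage point)

- reagent is single-handed; left-handed substrate and right-handed substrate are mirror images of each other, charged as a racemate, each of them at the stated concentration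
- left-handed product that was removed still counts
- what was read earlier has a scatter of 1 percentage point, one standard deviation
- additions bring no volume worth counting
- the handed part of reagent does not stay in what it makes, so the products of the two hands are mirror images too

- south-west: at 25 min add reagent, 50.0% of the amount charged, then wait 12 min
- north-east: at 25 min add racemization catalyst, 50.0% of the amount charged, then wait 12 min
- north-west: at 25 min raise the temperature by 10 K, then wait 12 min
- south-east: at 25 min take out 90% of the left-handed product then present, then wait 12 min
- south: change nothing and wait 12 min more

- left-handed product, in percent of the left-handed substrate and right-handed substrate together first charged, at 25 min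
- what to do for the largest gain in left-handed product; "none" if nothing gains more than 2 percentage points (south-west / north-east / north-west / south-east / south / none)
- left-handed product present, with what was taken out counted in, in percent of the left-handed substrate and right-handed substrate together first charged, after south-west
- left-handed product present, with what was taken out counted in, in percent of the left-handed substrate and right-handed substrate together first charged, after north-east

If each product costs one reagent and one substrate, the reagent and the two substrates together fall at the same rate, whatever the constants are. Integrated, that rate says that reagent minus substrates together stays at its charged value. Racemization cancels from the sum, since one hand merely becomes the other. The winter flask has a reagent cover of 1.25: the charge of reagent over the charge of the two substrates together. That is above one, so the reagent keeps 20.0% of its charge once the substrates are consumed.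

The midnight run has a cover of 0.625, below one. Reagent is therefore its limiting reagent, and its products of both hands together stop at 62.5% of the substrates charged.

One objection is that the cost of one reagent per product is assumed, and right-handed product was not read. But a cost of two would cap both products at 31.2%, and the midnight run reads more left-handed product than that, 38.1% at 120 s.

A second objection concerns the winter readings. Their mean, 57.2%, is higher than the 50.0% that the left-handed substrate supplied. So right-handed substrate crosses over, presumably through the racemization catalyst, and the cover gives both hands together, not their share.

A third objection is that a flat line might be a stall. The first and last winter readings differ by 0.5 percentage points, less than the scatter of 1 point, and the cover leaves reagent over. The reckoning therefore puts the stop on the substrates. It commits to 57.2% now, the same after south-west and north-east, and no option above 2 points.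

The forecast gives 57.2% now, 57.3% after south-west, 57.3% after north-east and none as best, saying: “Extra reagent or catalyst has nothing to act on.”

The simulation gives 56.8% now, 56.8% after south-west, 56.8% after north-east, and none as best.

    reagent + left-handed substrate → left-handed product (k = 27.0 M⁻¹ s⁻¹, Ea = 52.0 kJ mol⁻¹)
    reagent + right-handed substrate → right-handed product (k = 16.0 M⁻¹ s⁻¹, Ea = 59.0 kJ mol⁻¹)
    left-handed substrate + racemization catalyst ⇌ right-handed substrate + racemization catalyst, rate k3*[racemization catalyst]*[left-handed substrate] forward; the back reaction follows from the equilibrium constant (k = 860 M⁻¹ s⁻¹, Ea = 53.0 kJ mol⁻¹)
    (constants at 110 °C)

At 25.0 min the flask keeps 20% of its reagent, as the cover gave. The neighbour flask, the same flask but with 7.5 mM of reagent, has a cover of 0.750. At 25.0 min it holds 44.7% left-handed and 30.3% right-handed product, together 75.0%, with 0% of its reagent left. In the flask itself, the half-life of the slowest mode as it stands at 25.0 min is 0.289 min, far shorter than the 25 min asked about. Already at 2.50 min the flask holds 0% left-handed substrate and 56.8% left-handed product.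

The runs are calculated with made-up constants, and the scatter is random.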